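The hemiketal carbon C2 of the chromanone ring and the carboxyl carbon on the benzoic acid ring (ortho to the benzylic CH2) are one oxygen short of a six-membered acylal lactone. Deleting that ring oxygen leaves an indan-1-one spiro-fused at C2. The route builds a spiro[chromane-2,2′-indane]-1′,4-dione with a benzyl ether on the chromanone ring and two electron-withdrawing pivaloyloxy groups on the indanone ring. A peracid then inserts oxygen between C1′ and C2, which turns the five-membered ketone into the lactone in one operation. Hydrogenolysis and saponification release the hemiketal acid, and C2 is set last by crystallization with a chiral amine.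

Key step: step 8

Remark on the chemistry: in the free target C2 is a hemiketal that opens reversibly to an achiral 1,3-diketone, and any basic opening of the lactone passes through that open form; the locked spiro compounds are therefore carried as racemates, C2 is set once (step 10) by crystallization-induced transformation of an amine salt, and the crystalline acid is assumed to keep its configuration.

Step 1
Reactants: 1 5-heptylresorcinol
Product: 3 1-(2,4-dihydroxy-6-heptylphenyl)ethan-1-one, via ketiminium chloride 2 (not isolated)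
Conditions: MeCN, ZnCl2, HCl (g), Et2O, 0 °C; then H2O, 100 °C
Reagents that add atoms: acetonitrile CC#N; water O
Why: Houben–Hoesch acylation, in which the nitrilium ion attacks the ring carbon ortho to one hydroxyl and para to the other (next to the heptyl group) and the ketiminium salt is hydrolysed on heating in water; the isomer acylated between the two hydroxyls should be minor and is removed by crystallization.

Step 2
Reactants: 3 1-(2,4-dihydroxy-6-heptylphenyl)ethan-1-one
Product: 4 1-[4-(benzyloxy)-2-hydroxy-6-heptylphenyl]ethan-1-one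
Conditions: BnBr (1.05 equiv), K2CO3, acetone, 56 °C
Reagents that add atoms: benzyl bromide BrCc1ccccc1
Why: Williamson ether synthesis, selective for the 4-OH because the 2-OH is held in a hydrogen bond to the acetyl oxygen and is far less nucleophilic under carbonate conditions.

Step 3
Reactants: 4 1-[4-(benzyloxy)-2-hydroxy-6-heptylphenyl]ethan-1-one
Product: 5 2-[4-(benzyloxy)-2-hydroxy-6-heptylphenyl]-2-oxoacetaldehyde (arylglyoxal, dried by toluene azeotrope before use)
Conditions: SeO2 (1.3 equiv), 1,4-dioxane/H2O (20:1), 100 °C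
Reagents that add atoms: selenium dioxide O=[Se]=O
Why: Riley oxidation, in which selenium dioxide oxidises the enolisable methyl of the aryl methyl ketone to the aldehyde level and stops at the arylglyoxal, while the benzyl ether, the chelated phenol and the benzylic CH2 of the heptyl chain react far more slowly.

Step 4
Reactants: 6 3-(3,5-dimethoxyphenyl)propanoic acid
Product: 7 5,7-dimethoxy-2,3-dihydro-1H-inden-1-one
Conditions: Eaton's reagent (P2O5 in MsOH, as solvent), 60 °C
Reagents that add atoms: none
Why: intramolecular Friedel–Crafts acylation; the two ring positions next to the side chain are equivalent and each is ortho to one methoxy and para to the other, so only the 5,7-dimethoxy indanone can form.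

Step 5
Reactants: 7 5,7-dimethoxy-2,3-dihydro-1H-inden-1-one
Product: 8 5,7-dihydroxy-2,3-dihydro-1H-inden-1-one
Conditions: BBr3 (3.5 equiv), CH2Cl2, −78 °C → rt; then H2O
Reagents that add atoms: none
Why: Lewis-acid aryl methyl ether cleavage, in which boron tribromide removes both methyl groups (the peri 7-OMe first, helped by chelation to the ketone) and leaves the indanone untouched.

Step 6
Reactants: 8 5,7-dihydroxy-2,3-dihydro-1H-inden-1-one
Product: 9 1-oxo-2,3-dihydro-1H-indene-5,7-diyl bis(2,2-dimethylpropanoate)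
Conditions: PivCl (2.5 equiv), Et3N, DMAP (10 mol%), CH2Cl2, 0 °C → rt
Reagents that add atoms: pivaloyl chloride CC(C)(C)C(=O)Cl
Why: DMAP-catalysed O-acylation of both phenols; pivalates are chosen because they make the indanone aryl ring far less electron-rich than ethers would for step 8, survive acid and peracid, and are hydrolysed more slowly than the lactone in step 10.

Step 7
Reactants: 5 2-[4-(benzyloxy)-2-hydroxy-6-heptylphenyl]-2-oxoacetaldehyde; 9 1-oxo-2,3-dihydro-1H-indene-5,7-diyl bis(2,2-dimethylpropanoate)
Product: 11 rac-7-(benzyloxy)-5-heptyl-1′,4-dioxo-1′,3′-dihydrospiro[chromane-2,2′-indene]-5′,7′-diyl bis(2,2-dimethylpropanoate), via ene-dione 10 (not isolated)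
Conditions: p-TsOH·H2O (10 mol%), toluene, 4 Å MS, 80 → 110 °C
Reagents that add atoms: none
Why: acid-catalysed aldol condensation of the glyoxal aldehyde with the indanone CH2 gives the ene-dione, which under the same acid undergoes intramolecular oxa-Michael addition of the ortho-phenol to C2′ (6-endo closure at the carbon β to the more basic, benzyloxy-conjugated ring-A carbonyl, under thermodynamic control); the spiro centre forms as a racemate, which is intended.

Step 8
Reactants: 11 rac-7-(benzyloxy)-5-heptyl-1′,4-dioxo-1′,3′-dihydrospiro[chromane-2,2′-indene]-5′,7′-diyl bis(2,2-dimethylpropanoate)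
Product: 12 rac-7-(benzyloxy)-5-heptyl-1′,4-dioxospiro[chromane-2,3′-isochromane]-6′,8′-diyl bis(2,2-dimethylpropanoate)
Conditions: mCPBA (2.5 equiv), Na2HPO4 (solid), CH2Cl2, 0 °C → rt, dark
Reagents that add atoms: 3-chloroperbenzoic acid O=C(OO)c1cccc(Cl)c1
Why: The peracid adds to the indanone carbonyl C1′ to give a Criegee adduct, and the C1′–C2 bond then shifts to the proximal peroxide oxygen as 3-chlorobenzoate leaves (Baeyer–Villiger oxidation). The closest known reaction type is the Baeyer–Villiger oxidation of α-alkoxy ketones, in which the oxygen-bearing α-carbon migrates. The six-membered acylal lactone arises by ring expansion of the existing five-membered ketone through this 1,2-shift, not by a new cyclization. No stereocentre is created: C2 migrates with retention (in a single-enantiomer series only the CIP label would change, 2R ketone to 2S lactone), which has no consequence on the racemate used here. Attack at C1′ and not at C4 should be secured by the α-oxygen, the five-ring strain and the two pivaloyloxy groups at the indanone, whereas C4 is a vinylogous ester (O1 ortho, benzyloxy para) shielded by the C5 heptyl chain. Migration of the tertiary, O1-substituted C2 in preference to the aryl carbon should be secured by the same pivaloyloxy groups, which take away the donor character that benzyl ethers would give that ring, and the phosphate buffer keeps 3-chlorobenzoic acid from triggering β-elimination to the chromone.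

Step 9
Reactants: 12 rac-7-(benzyloxy)-5-heptyl-1′,4-dioxospiro[chromane-2,3′-isochromane]-6′,8′-diyl bis(2,2-dimethylpropanoate)
Product: 13 rac-5-heptyl-7-hydroxy-1′,4-dioxospiro[chromane-2,3′-isochromane]-6′,8′-diyl bis(2,2-dimethylpropanoate)
Conditions: H2 (1 atm), 10% Pd/C, EtOAc, rt
Reagents that add atoms: none
Why: catalytic hydrogenolysis of the benzyl aryl ether under neutral conditions that leave the pivalates, the acylal lactone and the hindered aryl ketone intact; the free 7-OH is needed so that in step 10 its phenoxide lowers the acidity of C3–H and blocks E1cB loss of the carboxylate from C2.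

Step 10
Reactants: 13 rac-5-heptyl-7-hydroxy-1′,4-dioxospiro[chromane-2,3′-isochromane]-6′,8′-diyl bis(2,2-dimethylpropanoate)
Product: 15 N,N-dimethyl-1-phenylethan-1-aminium 2-{[(2R)-5-heptyl-2,7-dihydroxy-4-oxochroman-2-yl]methyl}-4,6-dihydroxybenzoate, via racemic hemiketal acid 14 (not isolated)
Conditions: LiOH (10 equiv), degassed THF/H2O (2:1), Ar, 0 °C → rt; 1 M HCl to pH 3.5, 0 °C, EtOAc; heptane trituration (removes PivOH); then PhCH(Me)NMe2 (1.0 equiv, one enantiomer), MeCN, 40 → 5 °C, slurry with seeding
Reagents that add atoms: lithium hydroxide [Li+].[OH-]; N,N-dimethyl-1-phenylethylamine CC(N(C)C)c1ccccc1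
Why: saponification with acyl–oxygen cleavage opens the lactone (its carbonyl is activated by the two acyloxy groups) and then removes both pivalates, after which the hemiketal acid epimerises at C2 through its open 1,3-diketone while the less soluble ammonium salt crystallises (crystallization-induced diastereomer transformation); the hand of the tertiary amine (which cannot form an enaminone) is chosen so that this salt holds the (2R)-acid, which is checked on the first crystals.

Step 11
Reactants: 15 N,N-dimethyl-1-phenylethan-1-aminium 2-{[(2R)-5-heptyl-2,7-dihydroxy-4-oxochroman-2-yl]methyl}-4,6-dihydroxybenzoate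
Product: 16 2-{[(2R)-5-heptyl-2,7-dihydroxy-4-oxo-3,4-dihydro-2H-chromen-2-yl]methyl}-4,6-dihydroxybenzoic acid (CNP0232458.1)
Conditions: EtOAc, cold 0.5 M aq. HCl (1.05 equiv), 0 °C, contact under 2 min; Na2SO4; concentrate below 10 °C; precipitate with heptane
Reagents that add atoms: none
Why: acid–base salt break, in which the ammonium carboxylate is protonated by cold dilute acid and the free acid is precipitated at once, so that the hemiketal C2 has no time to equilibrate and keeps the R configuration fixed in the solid.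

Compound list

1 | 5-heptylresorcinol (5-heptylbenzene-1,3-diol) | CCCCCCCc1cc(O)cc(O)c1 | starting material
2 | 1-(2,4-dihydroxy-6-heptylphenyl)ethan-1-iminium chloride | CCCCCCCc1cc(O)cc(O)c1C(C)=[NH2+].[Cl-] | intermediate (not isolated)
3 | 1-(2,4-dihydroxy-6-heptylphenyl)ethan-1-one | CCCCCCCc1cc(O)cc(O)c1C(C)=O | intermediate
4 | 1-[4-(benzyloxy)-2-hydroxy-6-heptylphenyl]ethan-1-one | CCCCCCCc1cc(OCc2ccccc2)cc(O)c1C(C)=O | intermediate
5 | 2-[4-(benzyloxy)-2-hydroxy-6-heptylphenyl]-2-oxoacetaldehyde | CCCCCCCc1cc(OCc2ccccc2)cc(O)c1C(=O)C=O | intermediate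
6 | 3-(3,5-dimethoxyphenyl)propanoic acid | COc1cc(CCC(=O)O)cc(OC)c1 | starting material
7 | 5,7-dimethoxy-2,3-dihydro-1H-inden-1-one | COc1cc2c(c(OC)c1)C(=O)CC2 | intermediate
8 | 5,7-dihydroxy-2,3-dihydro-1H-inden-1-one | Oc1cc2c(c(O)c1)C(=O)CC2 | intermediate
9 | 1-oxo-2,3-dihydro-1H-indene-5,7-diyl bis(2,2-dimethylpropanoate) | CC(C)(C)C(=O)Oc1cc2c(c(OC(=O)C(C)(C)C)c1)C(=O)CC2 | intermediate
10 | (E)-2-{2-[4-(benzyloxy)-2-hydroxy-6-heptylphenyl]-2-oxoethylidene}-1-oxo-2,3-dihydro-1H-indene-5,7-diyl bis(2,2-dimethylpropanoate) | CCCCCCCc1cc(OCc2ccccc2)cc(O)c1C(=O)/C=C3\Cc4cc(OC(=O)C(C)(C)C)cc(OC(=O)C(C)(C)C)c4C3=O | intermediate (not isolated)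
11 | rac-7-(benzyloxy)-5-heptyl-1′,4-dioxo-1′,3′-dihydrospiro[chromane-2,2′-indene]-5′,7′-diyl bis(2,2-dimethylpropanoate) (key-step precursor) | CCCCCCCc1cc(OCc2ccccc2)cc2c1C(=O)CC3(C(=O)c4c(OC(=O)C(C)(C)C)cc(OC(=O)C(C)(C)C)cc4C3)O2 | intermediate
12 | rac-7-(benzyloxy)-5-heptyl-1′,4-dioxospiro[chromane-2,3′-isochromane]-6′,8′-diyl bis(2,2-dimethylpropanoate) (key-step product) | CCCCCCCc1cc(OCc2ccccc2)cc2c1C(=O)CC3(OC(=O)c4c(OC(=O)C(C)(C)C)cc(OC(=O)C(C)(C)C)cc4C3)O2 | intermediate
13 | rac-5-heptyl-7-hydroxy-1′,4-dioxospiro[chromane-2,3′-isochromane]-6′,8′-diyl bis(2,2-dimethylpropanoate) | CCCCCCCc1cc(O)cc2c1C(=O)CC3(OC(=O)c4c(OC(=O)C(C)(C)C)cc(OC(=O)C(C)(C)C)cc4C3)O2 | intermediate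
14 | rac-2-[(5-heptyl-2,7-dihydroxy-4-oxochroman-2-yl)methyl]-4,6-dihydroxybenzoic acid (C2 equilibrating in solution) | CCCCCCCc1cc(O)cc2c1C(=O)CC(O)(Cc1cc(O)cc(O)c1C(=O)O)O2 | intermediate (not isolated)
15 | N,N-dimethyl-1-phenylethan-1-aminium 2-{[(2R)-5-heptyl-2,7-dihydroxy-4-oxochroman-2-yl]methyl}-4,6-dihydroxybenzoate (configuration of the amine not encoded in the SMILES here or in step 10) | CCCCCCCc1cc(O)cc2c1C(=O)C[C@@](O)(Cc1cc(O)cc(O)c1C(=O)[O-])O2.CC([NH+](C)C)c1ccccc1 | intermediate
16 | 2-{[(2R)-5-heptyl-2,7-dihydroxy-4-oxo-3,4-dihydro-2H-chromen-2-yl]methyl}-4,6-dihydroxybenzoic acid | CCCCCCCc1cc(O)cc2c1C(=O)C[C@@](O)(Cc1cc(O)cc(O)c1C(=O)O)O2 | target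

Total step count: 11. Longest linear sequence: 8 steps (1, 2, 3, 7, 8, 9, 10, 11; the indanone branch 4, 5, 6, 7–11 is equally long).

Steps most likely to fail

Step 8 (key step). What may go wrong: migration of the aryl carbon in place of C2, peracid addition at the C4 carbonyl, or acid-induced β-elimination of the new carboxylate from C2. The fallback sets out from 9 and 3 and rejoins the route at 14; it cuts the same C1′–C2 bond by glycol-type cleavage instead of insertion. SeO2 (dioxane/H2O, 100 °C) oxidises 9 to 1,2-dioxo-2,3-dihydro-1H-indene-5,7-diyl bis(2,2-dimethylpropanoate) F1. Ketone 3 is silylated (TMSOTf, Et3N, CH2Cl2, 0 °C) to its tris(trimethylsilyl) enol ether F2. Mukaiyama aldol addition of F2 to the more electrophilic C2 ketone of F1 (Sc(OTf)3 cat., CH2Cl2, −40 °C; dilute HCl/THF work-up) should give the racemic α-ketol F3. NaIO4 (THF/H2O, rt) cleaves the α-ketol into carboxylic acid and ketone, and the keto acid closes to the hemiketal acid bis(pivalate) F4. LiOH as in step 10 then gives 14, which enters the crystallization of step 10.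

Step 10. What may go wrong: the salt oils out or both diastereomeric salts co-crystallise, so the equilibrating mixture is not funnelled into one C2 epimer; long exposure to base may also cleave the open 1,3-diketone. The fallback sets out from 14 and rejoins at 16. The racemic acid 14 is resolved by preparative chiral SFC on an immobilised polysaccharide phase (CO2/MeOH with 0.1% formic acid, column and receiver at 5 °C). The (2R) fraction is freeze-dried at once to give 16, and the (2S) fraction is left to re-equilibrate in solution and recycled.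

Step 7. What may go wrong: closure of the phenol onto C3 (5-exo) in place of C2′, Friedel–Crafts oligomerisation of the glyoxal on the electron-rich ring A, or stalling at the ene-dione. The fallback sets out from 9 and 1 and rejoins at 11; it makes the O1–C2′ bond first and closes the pyranone ring by C-acylation. CuBr2 (EtOAc/CHCl3, reflux) brominates 9 to 2-bromo-1-oxo-2,3-dihydro-1H-indene-5,7-diyl bis(2,2-dimethylpropanoate) F5. Mono-benzylation of 1 (BnBr 1 equiv, K2CO3, acetone) gives 3-(benzyloxy)-5-heptylphenol F6. Williamson coupling of F6 with F5 (K2CO3, acetone, rt) gives the 2-aryloxy indanone F7. Its enolate (NaH, THF, 0 °C) is alkylated with tert-butyl bromoacetate to the quaternary tert-butyl ester F8. TFA (CH2Cl2, rt) frees the acid F9. TFAA (CH2Cl2, 0 °C → rt) closes the chromanone by intramolecular Friedel–Crafts acylation para to the benzyloxy group and gives 11.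

Further compounds

F1 | step 8 | 1,2-dioxo-2,3-dihydro-1H-indene-5,7-diyl bis(2,2-dimethylpropanoate) | CC(C)(C)C(=O)Oc1cc2c(c(OC(=O)C(C)(C)C)c1)C(=O)C(=O)C2
F2 | step 8 | {[1-(2-heptyl-4,6-bis(trimethylsilyloxy)phenyl)ethenyl]oxy}trimethylsilane | CCCCCCCc1cc(O[Si](C)(C)C)cc(O[Si](C)(C)C)c1C(=C)O[Si](C)(C)C
F3 | step 8 | rac-2-[2-(2,4-dihydroxy-6-heptylphenyl)-2-oxoethyl]-2-hydroxy-1-oxo-2,3-dihydro-1H-indene-5,7-diyl bis(2,2-dimethylpropanoate) | CCCCCCCc1cc(O)cc(O)c1C(=O)CC3(O)Cc4cc(OC(=O)C(C)(C)C)cc(OC(=O)C(C)(C)C)c4C3=O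
F4 | step 8 | rac-2-[(5-heptyl-2,7-dihydroxy-4-oxochroman-2-yl)methyl]-4,6-bis(pivaloyloxy)benzoic acid | CCCCCCCc1cc(O)cc2c1C(=O)CC(O)(Cc1cc(OC(=O)C(C)(C)C)cc(OC(=O)C(C)(C)C)c1C(=O)O)O2
F0 | step 10 | none | none
F5 | step 7 | rac-2-bromo-1-oxo-2,3-dihydro-1H-indene-5,7-diyl bis(2,2-dimethylpropanoate) | CC(C)(C)C(=O)Oc1cc2c(c(OC(=O)C(C)(C)C)c1)C(=O)C(Br)C2
F6 | step 7 | 3-(benzyloxy)-5-heptylphenol | CCCCCCCc1cc(O)cc(OCc2ccccc2)c1
F7 | step 7 | rac-2-[3-(benzyloxy)-5-heptylphenoxy]-1-oxo-2,3-dihydro-1H-indene-5,7-diyl bis(2,2-dimethylpropanoate) | CCCCCCCc1cc(OCc2ccccc2)cc(OC3Cc4cc(OC(=O)C(C)(C)C)cc(OC(=O)C(C)(C)C)c4C3=O)c1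
F8 | step 7 | rac-tert-butyl 2-{2-[3-(benzyloxy)-5-heptylphenoxy]-1-oxo-5,7-bis(pivaloyloxy)-2,3-dihydro-1H-inden-2-yl}acetate | CCCCCCCc1cc(OCc2ccccc2)cc(OC3(CC(=O)OC(C)(C)C)Cc4cc(OC(=O)C(C)(C)C)cc(OC(=O)C(C)(C)C)c4C3=O)c1
F9 | step 7 | rac-2-{2-[3-(benzyloxy)-5-heptylphenoxy]-1-oxo-5,7-bis(pivaloyloxy)-2,3-dihydro-1H-inden-2-yl}acetic acid | CCCCCCCc1cc(OCc2ccccc2)cc(OC3(CC(=O)O)Cc4cc(OC(=O)C(C)(C)C)cc(OC(=O)C(C)(C)C)c4C3=O)c1
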